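Ring B of the target is a cyclohexene whose C7=C8 alkene, C8 methyl and contiguous stereocentres C5, C10 and C9 (drimane numbering) are the imprint of a Diels–Alder reaction between a 2-methyl diene and an (E)-2-methyl enoate. Joining C11–O to C1 as an ester makes this cycloaddition intramolecular: one enantioselective, Lewis acid-catalysed step forms C5–C6 and C9–C10, closes ring B together with a cis-fused γ-lactone and sets all three stereocentres. Its precursor is an acyclic (E)-3-methylpentadienyl (E)-2-methyl-2-enoate with the C3 ketone masked as a dithiolane. The lactone later releases C1 for the aldol closure of ring A and C11–OH for the coumarin ether.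

Key step: step 7

Remark 1: atoms carry drimane numbers throughout (C3 ketone, C4 gem-dimethyl, C5–H, C7=C8, C8–CH3, C9–C11–O, C10–CH3). The target is the (5R,9R,10S) isomer, with C11 axial and trans to the C10 methyl, which is what a cis-fused C11–O–C1 lactone delivers.
Remark 2: the C3 ketone is masked as a 1,3-dithiolane and not as an O,O-ketal, since the cationic boron Lewis acid of step 7 would bind and ionise an oxygen ketal.
Remark 3: a free 11-hydroxy-1-en-3-one holds its axial C11 hydroxyl over C1 and should close to the 1,11-ether. Steps 10 to 12 therefore pass through that ether deliberately and reopen it as a silyl ether.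
Remark 4: 2-(diethoxyphosphoryl)propanoic acid and both enantiomers of the o-tolyl oxazaborolidine are taken as purchasable.

Step 1
Reactants: 1 ethyl 2,2-dimethyl-3-oxobutanoate
Product: 2 ethyl 2-methyl-2-(2-methyl-1,3-dithiolan-2-yl)propanoate
Conditions: HSCH2CH2SH, BF3·OEt2, CH2Cl2, 0 °C to rt
Reagents that add atoms: ethane-1,2-dithiol, SCCS
Why: Lewis acid-promoted thioketalisation of the only ketone, which gives a mask that should survive hydride, base and the hard cationic Lewis acid used later.

Step 2
Reactants: 2 ethyl 2-methyl-2-(2-methyl-1,3-dithiolan-2-yl)propanoate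
Product: 3 2-methyl-2-(2-methyl-1,3-dithiolan-2-yl)propan-1-ol
Conditions: LiAlH4, Et2O, 0 °C
Reagents that add atoms: none
Why: hydride reduction of an ester to the primary alcohol, to which the dithiolane is inert.

Step 3
Reactants: 3 2-methyl-2-(2-methyl-1,3-dithiolan-2-yl)propan-1-ol
Product: 4 2-methyl-2-(2-methyl-1,3-dithiolan-2-yl)propanal
Conditions: SO3·pyridine, DMSO, Et3N, CH2Cl2, 0 °C
Reagents that add atoms: none
Why: Parikh–Doering oxidation, an activated-DMSO method that stops at the non-enolisable aldehyde and, unlike halogen or hypervalent iodine oxidants, should leave the dithiolane alone.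

Step 4
Reactants: 5 (E)-3-methylpent-2-en-4-yn-1-ol
Product: 6 (E)-3-methylpenta-2,4-dien-1-ol
Conditions: H2 (1 atm), Pd/CaCO3 poisoned with Pb(OAc)2, quinoline, EtOAc, rt, stopped after one equivalent of H2
Reagents that add atoms: none
Why: semihydrogenation of a terminal alkyne over lead-poisoned palladium, which should stop at the vinyl group and keep the E trisubstituted alkene.

Step 5
Reactants: 6 (E)-3-methylpenta-2,4-dien-1-ol; 7 2-(diethoxyphosphoryl)propanoic acid
Product: 8 (2E)-3-methylpenta-2,4-dien-1-yl 2-(diethoxyphosphoryl)propanoate
Conditions: DCC, DMAP (cat.), CH2Cl2, 0 °C to rt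
Reagents that add atoms: none
Why: Steglich esterification under neutral carbodiimide conditions, which avoids acid that could ionise the dienyl alcohol.

Step 6
Reactants: 8 (2E)-3-methylpenta-2,4-dien-1-yl 2-(diethoxyphosphoryl)propanoate; 4 2-methyl-2-(2-methyl-1,3-dithiolan-2-yl)propanal
Product: 9 (2E)-3-methylpenta-2,4-dien-1-yl (2E)-2,4-dimethyl-4-(2-methyl-1,3-dithiolan-2-yl)pent-2-enoate
Conditions: NaH, THF, 0 °C; then 4, 0 to 50 °C
Reagents that add atoms: none
Why: Horner–Wadsworth–Emmons olefination of an α-quaternary aldehyde with an α-methyl phosphonate, which should give the E trisubstituted enoate under thermodynamic control; the product has no γ-hydrogen and cannot deconjugate.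

Step 7
Reactants: 9 (2E)-3-methylpenta-2,4-dien-1-yl (2E)-2,4-dimethyl-4-(2-methyl-1,3-dithiolan-2-yl)pent-2-enoate
Product: 10 (3aR,7R,7aS)-4,7a-dimethyl-7-[2-(2-methyl-1,3-dithiolan-2-yl)propan-2-yl]-3a,6,7,7a-tetrahydro-2-benzofuran-1(3H)-one (cis-fused lactone; 3a-H cis to 7a-CH3, 7-H trans to 7a-CH3)
Conditions: 3,3-diphenyl-1-(2-methylphenyl)tetrahydro-1H,3H-pyrrolo[1,2-c][1,3,2]oxazaborole (20 mol%; the antipode that gives the 3aR,7R,7aS lactone), AlBr3 (16 mol%), CH2Cl2 (0.01 M), −78 to −20 °C
Reagents that add atoms: none
Why: Proposed new method: the cationic oxazaborolidinium Lewis acid binds the tether carbonyl of 9, lowers the enoate LUMO and lets the tethered diene add in a concerted, asynchronous, suprafacial [4+2] cycloaddition in which C5–C6 forms ahead of C9–C10; the closest known reaction types are the thermal intramolecular Diels–Alder reaction of pentadienyl acrylates and intermolecular oxazaborolidinium-catalysed Diels–Alder reactions of acrylic esters, and their union in an ester-tethered, catalytic, enantioselective form is the untested element. Ring B closes as the six-membered cycloadduct ring, and the γ-lactone closes in the fused mode because the three-atom tether C11–O–C1 joins the diene terminus C9 to the dienophile carbon C10. The trans relation of H5 and the C10 methyl follows from the E enoate, since addition is suprafacial on the dienophile. C9 is set relative to C10 by the endo position of the tether carbonyl, which the short tether favours (a trans-fused five-membered lactone on the new cyclohexene is strained) and which places the bulky C4 quaternary group exo, away from the diene, so that the E diene puts C11 cis to C1. The absolute configuration rests on the catalyst, whose aryl groups shield one face of the bound enoate; the step therefore needs enantioface selectivity from the catalyst and endo selectivity from the tether and the C4 group, while regiochemistry is fixed by the tether. The dithiolane is a poor donor for the hard boron cation and should not be ionised (AlBr3 is kept below the oxazaborolidine so that none is free), and low temperature and high dilution are meant to suppress ionisation of the dienyl ester and intermolecular cycloaddition.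

Step 8
Reactants: 10 cis-fused lactone
Product: 11 (3aR,7R,7aS)-4,7a-dimethyl-7-[2-(2-methyl-1,3-dithiolan-2-yl)propan-2-yl]-1,3,3a,6,7,7a-hexahydro-2-benzofuran-1-ol (lactol, both C1 epimers)
Conditions: i-Bu2AlH (1.1 equiv), CH2Cl2, −78 °C
Reagents that add atoms: none
Why: half-reduction of a lactone with a dialkylaluminium hydride, in which the tetrahedral aluminium alkoxide of this α-quaternary lactone should persist at −78 °C so that reduction stops at the lactol; dithiolane and alkene are inert.

Step 9
Reactants: 11 dithiolane lactol
Product: 12 3-[(3aR,7R,7aS)-1-hydroxy-4,7a-dimethyl-1,3,3a,6,7,7a-hexahydro-2-benzofuran-7-yl]-3-methylbutan-2-one (keto lactol, both C1 epimers)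
Conditions: MeI (excess), CaCO3, MeCN/H2O (4:1), 45 °C
Reagents that add atoms: water, O
Why: alkylative dethioketalisation (S-methylation, then hydrolysis of the thionium ion) under buffered neutral conditions that should leave the lactol and the trisubstituted alkene untouched.

Step 10
Reactants: 12 keto lactol
Product: 14 1,11-epoxydrim-7-en-3-one (ether oxygen on the C11 face of C1; C5, C9, C10 as in 19), via 11-hydroxydrima-1,7-dien-3-one 13 (not isolated)
Conditions: KOH, MeOH, 50 °C
Reagents that add atoms: none
Why: base-mediated intramolecular aldol condensation, in which the methyl ketone is the only enolisable site and the C1 aldehyde (open form of the lactol) cannot enolise, so a single six-membered closure should give the trans-fused enone 13 (C1 and C4 are trans on ring B), after which the freed axial C11 alkoxide, held over C1, adds in a 5-exo-trig oxa-Michael reaction that can only place the ether oxygen on the C11 face, which fixes C1; any 13 left at equilibrium converges with 14 on 15 in step 11.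

Step 11
Reactants: 14 1,11-epoxydrim-7-en-3-one
Product: 15 11-(triethylsilyloxy)drima-1,7-dien-3-one (C5, C9, C10 as in 19)
Conditions: Et3SiOTf (2.5 equiv), Et3N (4 equiv), CH2Cl2, 0 °C to rt
Reagents that add atoms: triethylsilyl trifluoromethanesulfonate, CC[Si](CC)(CC)OS(=O)(=O)C(F)(F)F
Why: silyl triflate/amine β-elimination of a β-alkoxy ketone, the reaction type used to open oxabicyclic ketones to silyloxy enones, in which the triethylsilyl enol ether expels the O-silylated C1–O bond and leaves C11 capped as a silyl ether that can no longer add to C1; the enone has no α′ or γ hydrogen and cannot react further.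

Step 12
Reactants: 15 11-(triethylsilyloxy)drima-1,7-dien-3-one
Product: 17 (5R,9R,10S)-11-hydroxydrim-7-en-3-one, via 11-(triethylsilyloxy)drim-7-en-3-one 16 (not isolated)
Conditions: [(Ph3P)CuH]6 (0.4 equiv), H2O (5 equiv), degassed toluene, rt; then 1 M HCl, THF, rt
Reagents that add atoms: none
Why: conjugate reduction with the phosphine copper hydride hexamer, which should deliver hydride only to the enone β-carbon C1 and spare the ketone and the isolated C7=C8 alkene (no stereocentre is created), followed by acid cleavage of the primary triethylsilyl ether.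

Step 13
Reactants: 17 (5R,9R,10S)-11-hydroxydrim-7-en-3-one; 18 umbelliferone (7-hydroxy-2H-chromen-2-one)
Product: 19 7-{[(5R,9R,10S)-3-oxodrim-7-en-11-yl]oxy}-2H-chromen-2-one, that is 7-{[(1R,4aR,8aS)-2,5,5,8a-tetramethyl-6-oxo-1,4,4a,5,6,7,8,8a-octahydronaphthalen-1-yl]methoxy}-2H-chromen-2-one
Conditions: PPh3, DIAD, THF, 0 °C to rt
Reagents that add atoms: none
Why: Mitsunobu etherification, in which the primary C11 alcohol is activated as its oxyphosphonium salt and displaced by the acidic phenol at a carbon that is not a stereocentre, under neutral conditions that should spare the coumarin lactone, the ketone and the alkene.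

Compound list
1 | ethyl 2,2-dimethyl-3-oxobutanoate | CCOC(=O)C(C)(C)C(C)=O | starting material
2 | ethyl 2-methyl-2-(2-methyl-1,3-dithiolan-2-yl)propanoate | CCOC(=O)C(C)(C)C1(C)SCCS1 | intermediate
3 | 2-methyl-2-(2-methyl-1,3-dithiolan-2-yl)propan-1-ol | OCC(C)(C)C1(C)SCCS1 | intermediate
4 | 2-methyl-2-(2-methyl-1,3-dithiolan-2-yl)propanal | O=CC(C)(C)C1(C)SCCS1 | intermediate
5 | (E)-3-methylpent-2-en-4-yn-1-ol | C#C/C(C)=C/CO | starting material
6 | (E)-3-methylpenta-2,4-dien-1-ol | C=C/C(C)=C/CO | intermediate
7 | 2-(diethoxyphosphoryl)propanoic acid | CCOP(=O)(OCC)C(C)C(=O)O | starting material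
8 | (2E)-3-methylpenta-2,4-dien-1-yl 2-(diethoxyphosphoryl)propanoate (racemic at the phosphonate carbon) | C=C/C(C)=C/COC(=O)C(C)P(=O)(OCC)OCC | intermediate
9 | (2E)-3-methylpenta-2,4-dien-1-yl (2E)-2,4-dimethyl-4-(2-methyl-1,3-dithiolan-2-yl)pent-2-enoate | C=C/C(C)=C/COC(=O)/C(C)=C/C(C)(C)C1(C)SCCS1 | intermediate
10 | (3aR,7R,7aS)-4,7a-dimethyl-7-[2-(2-methyl-1,3-dithiolan-2-yl)propan-2-yl]-3a,6,7,7a-tetrahydro-2-benzofuran-1(3H)-one | CC1=CC[C@@H](C(C)(C)C2(C)SCCS2)[C@]3(C)C(=O)OC[C@H]13 | intermediate
11 | (3aR,7R,7aS)-4,7a-dimethyl-7-[2-(2-methyl-1,3-dithiolan-2-yl)propan-2-yl]-1,3,3a,6,7,7a-hexahydro-2-benzofuran-1-ol (both C1 epimers) | CC1=CC[C@@H](C(C)(C)C2(C)SCCS2)[C@]3(C)C(O)OC[C@H]13 | intermediate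
12 | 3-[(3aR,7R,7aS)-1-hydroxy-4,7a-dimethyl-1,3,3a,6,7,7a-hexahydro-2-benzofuran-7-yl]-3-methylbutan-2-one (both C1 epimers) | CC1=CC[C@@H](C(C)(C)C(C)=O)[C@]3(C)C(O)OC[C@H]13 | intermediate
13 | 11-hydroxydrima-1,7-dien-3-one (C5, C9, C10 as in 19) | CC1=CC[C@H]2C(C)(C)C(=O)C=C[C@]2(C)[C@@H]1CO | intermediate (not isolated)
14 | 1,11-epoxydrim-7-en-3-one (ether oxygen on the C11 face of C1) | CC1=CC[C@H]2C(C)(C)C(=O)C[C@@H]3OC[C@H]1[C@]23C | intermediate
15 | 11-(triethylsilyloxy)drima-1,7-dien-3-one | CC1=CC[C@H]2C(C)(C)C(=O)C=C[C@]2(C)[C@@H]1CO[Si](CC)(CC)CC | intermediate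
16 | (5R,9R,10S)-11-(triethylsilyloxy)drim-7-en-3-one | CC1=CC[C@H]2C(C)(C)C(=O)CC[C@]2(C)[C@@H]1CO[Si](CC)(CC)CC | intermediate (not isolated)
17 | (5R,9R,10S)-11-hydroxydrim-7-en-3-one | CC1=CC[C@H]2C(C)(C)C(=O)CC[C@]2(C)[C@@H]1CO | intermediate
18 | umbelliferone (7-hydroxy-2H-chromen-2-one) | Oc1ccc2ccc(=O)oc2c1 | starting material
19 | 7-{[(1R,4aR,8aS)-2,5,5,8a-tetramethyl-6-oxo-1,4,4a,5,6,7,8,8a-octahydronaphthalen-1-yl]methoxy}-2H-chromen-2-one | CC1=CC[C@H]2C(C)(C)C(=O)CC[C@]2(C)[C@@H]1COc1ccc2ccc(=O)oc2c1 | target

Total step count: 13. Longest linear sequence: 11 steps (steps 1 to 3 and 6 to 13, from 1); the dienol branch (steps 4 and 5) joins at step 6.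

Steps most likely to fail

Step 7 (the proposed new method). The Lewis acid complex of the ester may stay in its extended ester conformation, so that cyclisation does not start below the temperature at which the dienyl C–O bond ionises. Discrimination between the two enoate faces may be weak. Some material may leak through the exo tether geometry. The fallback uses known chemistry, sets out from 9 and comes back at 10. Heating 9 at high dilution (o-dichlorobenzene, BHT, 160 to 180 °C, sealed vessel) is the established thermal intramolecular Diels–Alder reaction of pentadienyl acrylates and should give the racemic cis-lactone F1. Preparative chromatography on a chiral stationary phase (amylose tris(3,5-dimethylphenylcarbamate)) then separates the enantiomers and returns 10.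

Step 11. The silyl enol ether may form without cleavage of the C1–O bond, so that the ether ring stays closed or opens only in part. The fallback sets out from 14 and comes back at 17. It replaces silyl oxonium activation by a base-mediated retro-oxa-Michael reaction with acyl trapping: DBU, Ac2O and DMAP in toluene at 80 °C should drain the small equilibrium amount of 13 irreversibly into the enone acetate F2. Conjugate reduction with [(Ph3P)CuH]6 in wet toluene should then give the keto acetate F3, and K2CO3 in MeOH removes the acetate to return 17.

Step 13. Displacement at the axial, β-branched C11 oxyphosphonium next to the quaternary C10 may be slow, so that the activated alcohol is consumed by alkylation of the hydrazide or the reaction stalls. The fallback sets out from 17 and comes back at 19. It forms the ether bond at the aryl carbon instead: palladium-catalysed C–O coupling of 17 with purchased 7-bromo-2H-chromen-2-one ([(C3H5)PdCl]2, t-BuBrettPhos, Cs2CO3, toluene, 80 °C), with the weak carbonate base chosen to spare the coumarin lactone and to disfavour ketone α-arylation. It makes no further compound (entry F0).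

Further compounds
F1 | step 7 | racemic cis-lactone (equal amounts of 10 and its mirror image) | CC1=CC[C@@H](C(C)(C)C2(C)SCCS2)[C@]3(C)C(=O)OC[C@H]13.CC1=CC[C@H](C(C)(C)C2(C)SCCS2)[C@@]3(C)C(=O)OC[C@@H]13
F2 | step 11 | 11-acetoxydrima-1,7-dien-3-one (C5, C9, C10 as in 19) | CC1=CC[C@H]2C(C)(C)C(=O)C=C[C@]2(C)[C@@H]1COC(C)=O
F3 | step 11 | (5R,9R,10S)-11-acetoxydrim-7-en-3-one | CC1=CC[C@H]2C(C)(C)C(=O)CC[C@]2(C)[C@@H]1COC(C)=O
F0 | step 13 | none | none
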